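**Strategy.** Everything rests on building ring B last, on an internal alkyne that already carries ring A. In ring B, numbered C1'(=O), C2'(OH), C3'(Me), C4'(=O), C5'(ring A), C6'(phenethyl), the neighbours C5' and C6' hold the aryl and phenethyl groups as the two ends of an alkyne would, and the C4' carbonyl carbon can be a former CO ligand. A chromium alkenyl(methoxy)carbene therefore closes ring B in one operation, forming C1'–C6', C4'–C5' and C3'–C4', and replaces a tetra-ortho-substituted biaryl coupling by a Sonogashira reaction. The precursors are aryl alkyne 12, a 4-phenylbutynyl trimethoxytoluene carrying the methoxyphenethyl chain, and the alpha-ethoxypropenyl carbene complex 18; oxidation and hydrolysis finish the bis(hydroxyquinone).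

Key step: step 10

Assumption: the target is drawn without a descriptor for the hindered quinone–quinone axis, so the axis is made as a racemate.
Remark: ring A is numbered C1(=O), C2(OH), C3(Me), C4(=O), C5(biaryl), C6(chain), ring B the same with primes, and the arene precursors keep these locants. Commercial ethyl propenyl ether is a cis/trans mixture, so the Z ether is made from allyl ethyl ether (step 8).

**Route**

Step 1
Reactants: 1 2,4-dimethoxy-3-methylbenzaldehyde
Product: 3 2,4-dimethoxy-3-methylphenol, via aryl formate 2 (not isolated)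
Conditions: mCPBA, CH2Cl2, 0 °C to rt; then K2CO3 (cat.), MeOH, rt
Reagents that add atoms: 3-chloroperoxybenzoic acid (mCPBA), OOC(=O)c1cccc(Cl)c1
Why: Baeyer–Villiger (Dakin-type) oxidation, in which the electron-rich aryl group migrates to oxygen to give the aryl formate, which base-catalysed methanolysis should cleave to the phenol.

Step 2
Reactants: 3 2,4-dimethoxy-3-methylphenol
Product: 4 2-hydroxy-3,5-dimethoxy-4-methylbenzaldehyde
Conditions: MgCl2, Et3N, (CH2O)n, MeCN, reflux; aq. HCl work-up
Reagents that add atoms: paraformaldehyde (reacting as formaldehyde), C=O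
Why: Magnesium-mediated ortho-formylation of a phenol (Casnati–Skattebøl), in which the magnesium phenoxide delivers formaldehyde only to the carbon next to the phenol oxygen; C6 is the single free ortho position, so the site of the future chain is fixed by the mechanism and not by ring electronics.

Step 3
Reactants: 4 2-hydroxy-3,5-dimethoxy-4-methylbenzaldehyde
Product: 5 2,3,5-trimethoxy-4-methylbenzaldehyde
Conditions: MeI, K2CO3, DMF, rt
Reagents that add atoms: iodomethane, CI
Why: Williamson O-methylation of the only acidic group, the phenol, should proceed cleanly.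

Step 4
Reactants: 5 2,3,5-trimethoxy-4-methylbenzaldehyde; 6 (2-methoxybenzyl)triphenylphosphonium chloride
Product: 8 2,3,5-trimethoxy-1-[2-(2-methoxyphenyl)ethenyl]-4-methylbenzene (E/Z mixture expected; E isomer drawn), via phosphorus ylide 7 (not isolated)
Conditions: 6, KOt-Bu, THF, 0 °C; then 5, 0 °C to rt
Reagents that add atoms: none
Why: Wittig olefination of an aryl aldehyde with a semi-stabilised benzylic ylide; the alkene geometry is irrelevant because the double bond is saturated in the next step.

Step 5
Reactants: 8 2,3,5-trimethoxy-1-[2-(2-methoxyphenyl)ethenyl]-4-methylbenzene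
Product: 9 2,3,5-trimethoxy-1-[2-(2-methoxyphenyl)ethyl]-4-methylbenzene
Conditions: H2 (1 atm), 10% Pd/C, EtOAc, rt
Reagents that add atoms: none
Why: Heterogeneous catalytic hydrogenation of a stilbene double bond, under which aryl methyl ethers and the arenes are inert.

Step 6
Reactants: 9 2,3,5-trimethoxy-1-[2-(2-methoxyphenyl)ethyl]-4-methylbenzene
Product: 10 1-iodo-2,4,5-trimethoxy-3-methyl-6-[2-(2-methoxyphenyl)ethyl]benzene
Conditions: NIS (1 equiv), CF3CO2H (cat.), MeCN, 0 °C to rt
Reagents that add atoms: N-iodosuccinimide, O=C1CCC(=O)N1I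
Why: Electrophilic aromatic iodination at C5, the only free position of ring A (ortho to the C4 methoxy, para to the C2 methoxy group); the trialkoxy ring should be far more nucleophilic than the mono-methoxy side-chain ring, so one equivalent of NIS should iodinate ring A only.

Step 7
Reactants: 10 1-iodo-2,4,5-trimethoxy-3-methyl-6-[2-(2-methoxyphenyl)ethyl]benzene; 11 4-phenylbut-1-yne
Product: 12 2,4,5-trimethoxy-3-methyl-6-[2-(2-methoxyphenyl)ethyl]-1-(4-phenylbut-1-ynyl)benzene
Conditions: Pd(PPh3)2Cl2 (cat.), CuI (cat.), Et3N, DMF, 70 °C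
Reagents that add atoms: none
Why: Sonogashira coupling, in which the aryl iodide adds oxidatively to zerovalent palladium even between two ortho substituents and the slim copper acetylide of the terminal alkyne transmetalates without steric difficulty.

Step 8
Reactants: 13 allyl ethyl ether (3-ethoxyprop-1-ene)
Product: 14 (Z)-1-ethoxyprop-1-ene
Conditions: KOt-Bu (cat.), DMSO, rt to 60 °C; product distilled out
Reagents that add atoms: none
Why: Base-catalysed allyl-to-propenyl ether isomerisation, in which the potassium-chelated cisoid allyl anion is protonated at the terminal carbon and should give the Z enol ether under kinetic control.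

Step 9
Reactants: 14 (Z)-1-ethoxyprop-1-ene; 15 Cr(CO)6
Product: 18 pentacarbonyl[(Z)-2-ethoxy-1-methoxybut-2-en-1-ylidene]chromium, via alkenyllithium 16 (not isolated), via lithium acylchromate 17 (not isolated)
Conditions: t-BuLi, THF, −78 to 0 °C; Cr(CO)6, THF, 0 °C to rt; then Me3OBF4, CH2Cl2, 0 °C
Reagents that add atoms: trimethyloxonium tetrafluoroborate, C[O+](C)C.F[B-](F)(F)F
Why: Fischer carbene synthesis: deprotonation at the oxygen-bearing vinylic carbon with retention of alkene geometry, addition of the alkenyllithium to a CO ligand of Cr(CO)6, and O-methylation of the acylchromate by a hard methylating agent.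

Step 10
Reactants: 12 2,4,5-trimethoxy-3-methyl-6-[2-(2-methoxyphenyl)ethyl]-1-(4-phenylbut-1-ynyl)benzene; 18 pentacarbonyl[(Z)-2-ethoxy-1-methoxybut-2-en-1-ylidene]chromium
Product: 20 3-ethoxy-4-methoxy-2-methyl-5-(2-phenylethyl)-6-{2,4,5-trimethoxy-3-methyl-6-[2-(2-methoxyphenyl)ethyl]phenyl}phenol, via tricarbonylchromium arene complex 19 (not isolated)
Conditions: 18 (excess), THF, 55 °C, Ar; then air, rt
Reagents that add atoms: none
Why: Dötz benzannulation: thermal loss of one CO from 18 frees a site on zerovalent chromium, alkyne 12 inserts into the chromium–carbene bond (C1'–C6'), a CO ligand inserts to give a chromium-bound dienylketene (C4'–C5'), the ketene carbon closes onto the propenyl CH carbon (C3'–C4'), and tautomerisation gives the phenol, which air then frees from Cr(CO)3. The closest known reaction type is the benzannulation of alkenyl(alkoxy)carbene complexes of chromium, alpha-alkoxyalkenyl ones included, with internal and ortho-substituted aryl alkynes. Ring B is closed by a six-electron electrocyclisation of the dienylketene after the first two bonds have formed at the metal. No stereocentre is created, and the hindered biaryl axis should form as a racemate, which is all the target requires. The step needs one orientation of insertion, carbene carbon on the phenethyl-bearing alkyne carbon, and the bulk of the 2,6-disubstituted ring A aryl group against a primary CH2 should secure it, because the larger alkyne substituent ends next to the CO-derived carbon.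

Step 11
Reactants: 20 3-ethoxy-4-methoxy-2-methyl-5-(2-phenylethyl)-6-{2,4,5-trimethoxy-3-methyl-6-[2-(2-methoxyphenyl)ethyl]phenyl}phenol
Product: 21 2-ethoxy-5-{4-methoxy-5-methyl-2-[2-(2-methoxyphenyl)ethyl]-3,6-dioxocyclohexa-1,4-dien-1-yl}-3-methyl-6-(2-phenylethyl)cyclohexa-2,5-diene-1,4-dione
Conditions: (NH4)2Ce(NO3)6 (4–5 equiv), MeCN/H2O, 0 °C
Reagents that add atoms: water, O
Why: Oxidative demethylation by tetravalent cerium: the para-methoxyphenol of ring B and the para-dimethoxyarene of ring A should each give the 1,4-benzoquinone with loss of methanol, while the C2 methoxy and C2' ethoxy groups stay as vinylogous esters and the mono-methoxy side-chain ring is too electron-poor to be oxidised.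

Step 12
Reactants: 21 bis(alkoxyquinone)
Product: 22 2-hydroxy-5-{4-hydroxy-5-methyl-2-[2-(2-methoxyphenyl)ethyl]-3,6-dioxocyclohexa-1,4-dien-1-yl}-3-methyl-6-(2-phenylethyl)cyclohexa-2,5-diene-1,4-dione (CNP0202346.0)
Conditions: NaOH (1 M aq.), THF/H2O, 0 °C to rt, Ar; aq. HCl work-up
Reagents that add atoms: sodium hydroxide, [Na+].[OH-]
Why: Alkoxyquinone hydrolysis by addition–elimination of hydroxide at the two alkoxy-bearing carbons of the vinylogous esters; both quinones are fully substituted, so no free position is open to conjugate addition, and acidification should return the bis(hydroxyquinone).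

**Compound list**

1 | 2,4-dimethoxy-3-methylbenzaldehyde | COc1ccc(C=O)c(OC)c1C | starting material
2 | 2,4-dimethoxy-3-methylphenyl formate | COc1ccc(OC=O)c(OC)c1C | intermediate
3 | 2,4-dimethoxy-3-methylphenol | COc1ccc(O)c(OC)c1C | intermediate
4 | 2-hydroxy-3,5-dimethoxy-4-methylbenzaldehyde | COc1cc(C=O)c(O)c(OC)c1C | intermediate
5 | 2,3,5-trimethoxy-4-methylbenzaldehyde | COc1cc(C=O)c(OC)c(OC)c1C | intermediate
6 | (2-methoxybenzyl)triphenylphosphonium chloride | COc1ccccc1C[P+](c1ccccc1)(c1ccccc1)c1ccccc1.[Cl-] | starting material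
7 | (2-methoxybenzylidene)triphenylphosphorane | COc1ccccc1C=P(c1ccccc1)(c1ccccc1)c1ccccc1 | intermediate
8 | 2,3,5-trimethoxy-1-[2-(2-methoxyphenyl)ethenyl]-4-methylbenzene (E/Z mixture expected, E drawn) | COc1ccccc1/C=C/c1cc(OC)c(C)c(OC)c1OC | intermediate
9 | 2,3,5-trimethoxy-1-[2-(2-methoxyphenyl)ethyl]-4-methylbenzene | COc1ccccc1CCc1cc(OC)c(C)c(OC)c1OC | intermediate
10 | 1-iodo-2,4,5-trimethoxy-3-methyl-6-[2-(2-methoxyphenyl)ethyl]benzene | COc1c(C)c(OC)c(OC)c(CCc2ccccc2OC)c1I | intermediate
11 | 4-phenylbut-1-yne | C#CCCc1ccccc1 | starting material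
12 | 2,4,5-trimethoxy-3-methyl-6-[2-(2-methoxyphenyl)ethyl]-1-(4-phenylbut-1-ynyl)benzene | COc1c(C)c(OC)c(OC)c(CCc2ccccc2OC)c1C#CCCc1ccccc1 | intermediate
13 | allyl ethyl ether (3-ethoxyprop-1-ene) | C=CCOCC | starting material
14 | (Z)-1-ethoxyprop-1-ene | CCO/C=C\C | intermediate
15 | chromium hexacarbonyl, Cr(CO)6 | O=C=[Cr](=C=O)(=C=O)(=C=O)(=C=O)=C=O | starting material
16 | (Z)-1-ethoxy-1-lithioprop-1-ene | CCO/C([Li])=C\C | intermediate
17 | lithium pentacarbonyl[(Z)-2-ethoxy-1-oxidobut-2-en-1-ylidene]chromate | [Li+].[O-]C(=[Cr](=C=O)(=C=O)(=C=O)(=C=O)=C=O)/C(OCC)=C/C | intermediate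
18 | pentacarbonyl[(Z)-2-ethoxy-1-methoxybut-2-en-1-ylidene]chromium | COC(=[Cr](=C=O)(=C=O)(=C=O)(=C=O)=C=O)/C(OCC)=C/C | intermediate
19 | tricarbonylchromium complex of 20, Cr(CO)3 bound eta-6 to ring B (drawn as two parts) | CCOc1c(C)c(O)c(-c2c(OC)c(C)c(OC)c(OC)c2CCc2ccccc2OC)c(CCc2ccccc2)c1OC.O=C=[Cr](=C=O)=C=O | intermediate
20 | 3-ethoxy-4-methoxy-2-methyl-5-(2-phenylethyl)-6-{2,4,5-trimethoxy-3-methyl-6-[2-(2-methoxyphenyl)ethyl]phenyl}phenol (racemic axis) | CCOc1c(C)c(O)c(-c2c(OC)c(C)c(OC)c(OC)c2CCc2ccccc2OC)c(CCc2ccccc2)c1OC | intermediate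
21 | 2-ethoxy-5-{4-methoxy-5-methyl-2-[2-(2-methoxyphenyl)ethyl]-3,6-dioxocyclohexa-1,4-dien-1-yl}-3-methyl-6-(2-phenylethyl)cyclohexa-2,5-diene-1,4-dione | COc1ccccc1CCC1=C(C2=C(CCc3ccccc3)C(=O)C(OCC)=C(C)C2=O)C(=O)C(C)=C(OC)C1=O | intermediate
22 | 2-hydroxy-5-{4-hydroxy-5-methyl-2-[2-(2-methoxyphenyl)ethyl]-3,6-dioxocyclohexa-1,4-dien-1-yl}-3-methyl-6-(2-phenylethyl)cyclohexa-2,5-diene-1,4-dione (CNP0202346.0) | COc1ccccc1CCC1=C(C2=C(CCc3ccccc3)C(=O)C(O)=C(C)C2=O)C(=O)C(C)=C(O)C1=O | target

**Step count and risks**

Total step count: 12. Longest linear sequence: 10 steps (steps 1–7, then 10–12); the carbene branch (steps 8–9) joins at step 10.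

Steps most likely to fail:

1. Step 10. Insertion of the crowded triple bond may be slower than thermal decay of the carbene complex, or the alkyne may insert with the reverse orientation or end in five-membered-ring products without CO uptake. The fallback forms the biaryl bond by cross-coupling instead of ring construction; it sets out from 5 and 10 and comes back at the target 22. Aldehyde 5 would be taken through the conditions of steps 4–6 with benzyltriphenylphosphonium chloride in place of 6, giving 2,3,5-trimethoxy-4-methyl-1-(2-phenylethenyl)benzene F1, then 2,3,5-trimethoxy-4-methyl-1-(2-phenylethyl)benzene F2, then 1-iodo-2,4,5-trimethoxy-3-methyl-6-(2-phenylethyl)benzene F3. Iodide 10 would be converted by iodine–lithium exchange (n-BuLi, THF, −78 °C) and 2-isopropoxy-4,4,5,5-tetramethyl-1,3,2-dioxaborolane into the ring A pinacol boronate F4. Suzuki–Miyaura coupling of F3 with F4 (Pd(OAc)2, SPhos, K3PO4, toluene/H2O, 100 °C) should give the hexamethoxy biaryl F5. Oxidation with (NH4)2Ce(NO3)6 as in step 11 should give the bis(methoxyquinone) F6, and NaOH hydrolysis as in step 12 should give 22.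

2. Step 9. Allylic deprotonation or incomplete alpha-lithiation of the enol ether may compete, so that too little of the alkenyllithium reaches Cr(CO)6. The fallback makes the same alkenyllithium by tin–lithium exchange instead of deprotonation; it sets out from 15, which is used unchanged, and comes back at 16. Commercial 1-ethoxyprop-1-yne would be hydrostannylated by syn addition (Bu3SnH, Pd(PPh3)4 cat., THF), which should place tin on the oxygen-bearing carbon and give (E)-tributyl(1-ethoxyprop-1-enyl)stannane F7. Treatment with n-BuLi (THF, −78 °C) should give 16 with the same geometry, which is added to 15 and methylated as in step 9.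

3. Step 12. Hydroxide may degrade the bis-quinone (tautomerisation to quinone methides at the benzylic CH2 groups, redox side reactions) faster than it displaces the alkoxy groups from the hindered, fully substituted vinylogous esters. The fallback exchanges the alkoxy groups for an amine and hydrolyses under acid; it sets out from 21 and comes back at 22. Dimethylamine in EtOH at rt should displace both alkoxy groups by addition–elimination and give the bis(dimethylaminoquinone) F8, and warm dilute aqueous HCl in AcOH should hydrolyse the two vinylogous amides to 22.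

Further compounds
F1 | step 10 | 2,3,5-trimethoxy-4-methyl-1-(2-phenylethenyl)benzene (E/Z mixture expected, E drawn) | COc1cc(/C=C/c2ccccc2)c(OC)c(OC)c1C
F2 | step 10 | 2,3,5-trimethoxy-4-methyl-1-(2-phenylethyl)benzene | COc1cc(CCc2ccccc2)c(OC)c(OC)c1C
F3 | step 10 | 1-iodo-2,4,5-trimethoxy-3-methyl-6-(2-phenylethyl)benzene | COc1c(C)c(OC)c(OC)c(CCc2ccccc2)c1I
F4 | step 10 | 2-{2,4,5-trimethoxy-3-methyl-6-[2-(2-methoxyphenyl)ethyl]phenyl}-4,4,5,5-tetramethyl-1,3,2-dioxaborolane | COc1c(C)c(OC)c(OC)c(CCc2ccccc2OC)c1B1OC(C)(C)C(C)(C)O1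
F5 | step 10 | 2,2',4,4',5,5'-hexamethoxy-3,3'-dimethyl-6-[2-(2-methoxyphenyl)ethyl]-6'-(2-phenylethyl)biphenyl | COc1c(C)c(OC)c(OC)c(CCc2ccccc2OC)c1-c1c(OC)c(C)c(OC)c(OC)c1CCc1ccccc1
F6 | step 10 | 2-methoxy-5-{4-methoxy-5-methyl-2-[2-(2-methoxyphenyl)ethyl]-3,6-dioxocyclohexa-1,4-dien-1-yl}-3-methyl-6-(2-phenylethyl)cyclohexa-2,5-diene-1,4-dione | COc1ccccc1CCC1=C(C2=C(CCc3ccccc3)C(=O)C(OC)=C(C)C2=O)C(=O)C(C)=C(OC)C1=O
F7 | step 9 | (E)-tributyl(1-ethoxyprop-1-enyl)stannane | CCCC[Sn](CCCC)(CCCC)/C(OCC)=C/C
F8 | step 12 | 2-(dimethylamino)-5-{4-(dimethylamino)-5-methyl-2-[2-(2-methoxyphenyl)ethyl]-3,6-dioxocyclohexa-1,4-dien-1-yl}-3-methyl-6-(2-phenylethyl)cyclohexa-2,5-diene-1,4-dione | COc1ccccc1CCC1=C(C2=C(CCc3ccccc3)C(=O)C(N(C)C)=C(C)C2=O)C(=O)C(C)=C(N(C)C)C1=O
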